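Remark on the chemistry: the SMILES contains no stereocentre and no stereogenic double bond. The target is achiral, so the request for a single enantiomer is met by the constitution alone.

## Analysis of the target

Target 15 is 2,4-dihydroxy-6-pentadecylphenyl acetate. It is one benzene ring, numbered here C1 (acetoxy oxygen O1), C2 (hydroxyl O2), C3 (H), C4 (hydroxyl O4), C5 (H) and C6 (unbranched C15H31 chain). With no stereochemical element to set or preserve, the whole difficulty is regiochemical. The ring is a hydroxyquinol whose three oxygens must be told apart. The single acyl group sits on O1, the most hindered and least reactive oxygen, wedged between C2–O2 and the C6 chain, so direct acetylation of the triol would hit O4 and O2 first. O1–Ac and O2–H are ortho, so base, nucleophilic solvents or strong acid can move the acetyl group from O1 to O2 through a five-membered orthoacid, and any intermediate with a free 1,4-dihydroxy pair is oxidised by air to the hydroxyquinone. The last operations must therefore be neutral, aprotic and non-oxidising. The feature that invites the strategy is the contiguous segment C1–C2–C3–C4, which carries O, O, H, O with O1 para to O4: this is atom for atom a semisquaric ester (a C4 ring with three oxygens and one hydrogen), while C5–C6 plus the chain are a 1,1-disubstituted alkene. If the benzene ring is grown from these two pieces, C1 is a tertiary carbinol carbon before the arene exists, and O1 is then the only free oxygen in the flask, so the hardest acetylation becomes the easiest one.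

## Retrosynthetic reasoning

**15 ⇒ 14.** Only the O2–H bond is changed: O2 carries a benzyl group in 14. Benzyl is chosen because its removal is a neutral hydrogenolysis in an aprotic solvent. That is the one type of deprotection that gives the ortho acetate no reason to migrate. Nothing else in 14 differs from 15.

**14 ⇒ 11 (key disconnection).** The ring bond C4–C5 is cut and a σ bond C1–C4 is drawn across the ring, so the benzene contracts to the cyclobutenone 11. The four ring atoms of 11 are the future C1 (quaternary, already bearing O1–Ac), C2 (O-benzyl), C3 (H) and C4 (C=O). The side arm on C1 is the future C6(chain)=C5H2.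

- This cut is chosen because it is the only one that removes the regiochemical problem instead of managing it. All six ring atoms arrive with their substituents, and the three oxygens are already an ester, an ether and a carbonyl.
- The forward reaction opens the four-membered ring to the dienylketene 12, closes the six-membered ring to 13 and enolises to 14. It needs no reagent and must leave the acetate untouched.

**11 ⇒ 5 + 8 + an acetyl donor.** The C1–C6 bond and the O1–acyl bond are cut.

- The alkenyllithium 9, made from bromide 8, adds to the ketone-type carbonyl of the benzyl semisquarate 5.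
- The resulting tertiary alkoxide 10 is acetylated in the same flask.
- Three components are joined around C1 in one operation.
- The push–pull deactivation of the other carbonyl of 5 decides which carbon becomes C1.

**5 ⇒ 3 ⇒ 1 + 2.** The C3–H bond is traced back to a C–O bond. One carbonyl of the symmetrical diester 3 takes up hydride to give 4. An acid-induced 1,3-carbonyl transposition then expels one molecule of 2, leaving H on C3 and the benzyl ether on C2. Diester 3 comes from esterification of 1 with 2, so the protecting group costs no separate step.

**8 ⇒ 6 + 7.** The allylic C–C bond next to C6 is cut. A C14 Grignard reagent 6 displaces the allylic bromide of 7. This delivers the whole chain, the 1,1-disubstituted alkene and the halogen handle in one step.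

## Alternatives that were turned down

**Alternative 1:** the textbook route, which functionalises a purchased arene by cutting the C6–chain bond and the C1–O1 bond.

- Forward: Wittig olefination of 3,5-dimethoxybenzaldehyde A1 with a C14 ylide, hydrogenation and demethylation give 5-pentadecylresorcinol A2. Bis-benzylation and Vilsmeier–Haack formylation give 2,4-bis(benzyloxy)-6-pentadecylbenzaldehyde A3. Dakin or Baeyer–Villiger oxidation, acetylation of the freed hindered phenol and hydrogenolysis finish the sequence.
- Turned down: this is eight to nine linear steps, of which one builds the skeleton.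
- O1 enters through a carbon atom that is attached only to be excised.
- The formylation must choose the crowded carbon next to the chain over the position between the two oxygens.
- Two protecting-group regimes (methyl off, benzyl on, benzyl off) are needed. No step simplifies the problem; each repairs one group.

**Alternative 2:** the biomimetic route, which cuts the ring bond C1–C6 (aldol) and inserts O1 between C1 and a C-acetyl group.

- Forward: aldol–dehydration of tricosane-2,4,6,8-tetraone A4 gives 1-(2,4-dihydroxy-6-pentadecylphenyl)ethan-1-one A5. Peracid Baeyer–Villiger aryl migration then turns C-acetyl into O1-acetyl without any selection among the oxygens.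
- Turned down: A4 has two nearly equivalent cyclisation modes. The methyl ketone is the less hindered electrophile, so the wrong mode, leading to 1-(2,4-dihydroxy-6-methylphenyl)hexadecan-1-one A6, is favoured by structure. O-cyclisation to pyranones also competes.
- In A5 the carbonyl is deactivated by the hydrogen bond from O2–H and by two donor oxygens, while the free resorcinol ring is the better target for a peracid.
- Protecting both phenols puts back the steps that the idea was meant to save.

**Alternative 3:** Dötz benzannulation, which cuts C1–C2, C1–C6 and C4–C5 in a [3+2+1] union.

- Forward: pentacarbonyl[(2E)-1,3-bis(benzyloxy)prop-2-en-1-ylidene]chromium A7, heptadec-1-yne A8 and a CO ligand combine. O1 comes from CO and appears as the only free phenol. It is acetylated in situ to 2,4-bis(benzyloxy)-6-pentadecylphenyl acetate A9, which is then hydrogenolysed.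
- Turned down: the differentiation logic matches the chosen route, but the β-oxygen donor that O2 demands enriches the metal-bound vinylcarbene. This disfavours CO insertion, so five-membered carbocycles are the mechanistically preferred outcome.
- A7 needs several steps from the metal carbonyl, chromium is stoichiometric, and two benzyl groups are carried instead of one.

Key step: step 5

## Route

Step 1
Reactants: 1 squaric acid (3,4-dihydroxycyclobut-3-ene-1,2-dione); 2 benzyl alcohol
Product: 3 dibenzyl squarate [3,4-bis(benzyloxy)cyclobut-3-ene-1,2-dione]
Conditions: 2 (2.5 equiv), toluene, reflux, Dean–Stark trap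
Reagents that add atoms: none
Why: Azeotropic Fischer-type esterification of a vinylogous carboxylic acid; 1 is acidic enough to catalyse its own addition–elimination with the alcohol, and removal of water drives both hydroxyl groups to the diester.

Step 2
Reactants: 3 dibenzyl squarate
Product: 5 3-(benzyloxy)cyclobut-3-ene-1,2-dione (benzyl semisquarate), via hydroxycyclobutenone 4 (not isolated)
Conditions: LiAlH(Ot-Bu)3 (1.05 equiv), THF, −78 to −20 °C; then 2 M HCl, CH2Cl2, rt
Reagents that add atoms: water, O
Why: Chemoselective 1,2-reduction with a hindered aluminium hydride should stop at 4, because the remaining carbonyl is a donor-substituted vinylogous ester. Acid then ionises the allylic carbinol, water adds to the oxocarbenium carbon and benzyl alcohol leaves (the 1,3-carbonyl transposition known for squarate 1,2-adducts), which puts H on the future C3 and keeps the benzyl ether on the future C2.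

Step 3
Reactants: 6 tetradecylmagnesium chloride (commercial THF solution); 7 2,3-dibromoprop-1-ene
Product: 8 2-bromoheptadec-1-ene
Conditions: CuI (5 mol %), THF, 0 °C to rt
Reagents that add atoms: none
Why: Copper-catalysed allylic substitution of a Grignard reagent on 2,3-dibromopropene; the SN2 and SN2' paths give the same product, and the vinylic C–Br bond is inert under these conditions.

Step 4
Reactants: 8 2-bromoheptadec-1-ene; 5 3-(benzyloxy)cyclobut-3-ene-1,2-dione
Product: 11 2-(benzyloxy)-1-(heptadec-1-en-2-yl)-4-oxocyclobut-2-en-1-yl acetate (racemic), via alkenyllithium 9 (not isolated), via lithium alkoxide 10 (not isolated)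
Conditions: 8, t-BuLi (2.0 equiv), Et2O, −78 °C; cannulated into 5, THF, −78 °C; then Ac2O (1.5 equiv), −78 to 0 °C
Reagents that add atoms: acetic anhydride, CC(=O)OC(C)=O
Why: Bromine–lithium exchange puts the metal on the future C6, and the hard organolithium adds 1,2 to the ketone-type carbonyl of 5 (next to C–OBn) rather than to the push–pull deactivated vinylogous ester carbonyl, as is general for 3-alkoxycyclobutenediones. The tertiary alkoxide 10 is the only oxygen nucleophile present and is acetylated in situ. The new stereocentre forms as a racemate and is erased in step 5.

Step 5
Reactants: 11 2-(benzyloxy)-1-(heptadec-1-en-2-yl)-4-oxocyclobut-2-en-1-yl acetate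
Product: 14 2-(benzyloxy)-4-hydroxy-6-pentadecylphenyl acetate, via dienylketene 12 (not isolated), via cyclohexadienone 13 (not isolated)
Conditions: dry degassed toluene (0.02 M), 110 °C, Ar
Reagents that add atoms: none
Why: This is the thermal ring expansion of a 4-alkenyl-4-oxycyclobutenone, the known electrocyclic benzannulation that gives mono-O-protected hydroquinones. Heat breaks the strained C1–C4 σ bond in a conrotatory 4π electrocyclic opening to the dienylketene 12. Torquoselectivity turns the oxygen donor on C1 outward and the alkenyl arm inward, so the =C5H2 terminus lies next to the ketene carbon C4; the opening is reversible, so a ketene of the wrong geometry returns to 11. The benzene ring closes by a thermal disrotatory 6π electrocyclisation that forms only the C4–C5 bond and gives 13, whose irreversible enolisation to 14 drains the equilibria. No stereocentre is created and the one in 11 is destroyed, so racemic 11 suffices. Regiochemistry is not a selectivity question, because each of the six ring atoms arrives with its substituent fixed by the connectivity of 11. The one selectivity needed is that the acetyl group stays on O1: O2 is benzylated, the new O4–H is para and out of reach, and the medium is neutral and aprotic. High dilution and a dry solvent keep 12 from being intercepted intermolecularly.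

Step 6
Reactants: 14 2-(benzyloxy)-4-hydroxy-6-pentadecylphenyl acetate
Product: 15 2,4-dihydroxy-6-pentadecylphenyl acetate (target)
Conditions: H2 (1 atm), 10% Pd/C, EtOAc, rt; filtration and evaporation under Ar
Reagents that add atoms: none
Why: Catalytic hydrogenolysis of an aryl benzyl ether under neutral aprotic conditions; the aryl acetate, the phenols and the saturated chain are inert, and no base or nucleophilic solvent is present that could start an O1-to-O2 acetyl shift.

## Compound list

1 | squaric acid (3,4-dihydroxycyclobut-3-ene-1,2-dione) | O=C1C(O)=C(O)C1=O | starting material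
2 | benzyl alcohol | OCc1ccccc1 | starting material
3 | dibenzyl squarate, 3,4-bis(benzyloxy)cyclobut-3-ene-1,2-dione | O=C1C(OCc2ccccc2)=C(OCc2ccccc2)C1=O | intermediate
4 | 2,3-bis(benzyloxy)-4-hydroxycyclobut-2-en-1-one (racemic, not isolated) | O=C1C(OCc2ccccc2)=C(OCc2ccccc2)C1O | intermediate
5 | 3-(benzyloxy)cyclobut-3-ene-1,2-dione | O=C1C=C(OCc2ccccc2)C1=O | intermediate
6 | tetradecylmagnesium chloride | CCCCCCCCCCCCCC[Mg]Cl | starting material
7 | 2,3-dibromoprop-1-ene | C=C(Br)CBr | starting material
8 | 2-bromoheptadec-1-ene | C=C(Br)CCCCCCCCCCCCCCC | intermediate
9 | heptadec-1-en-2-yllithium (not isolated) | [Li]C(=C)CCCCCCCCCCCCCCC | intermediate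
10 | lithium 2-(benzyloxy)-1-(heptadec-1-en-2-yl)-4-oxocyclobut-2-en-1-olate (racemic, not isolated) | O=C1C=C(OCc2ccccc2)C1(O[Li])C(=C)CCCCCCCCCCCCCCC | intermediate
11 | 2-(benzyloxy)-1-(heptadec-1-en-2-yl)-4-oxocyclobut-2-en-1-yl acetate (racemic) | O=C1C=C(OCc2ccccc2)C1(OC(C)=O)C(=C)CCCCCCCCCCCCCCC | intermediate
12 | (3Z)-4-acetoxy-3-(benzyloxy)-5-methylideneicosa-1,3-dien-1-one (dienylketene, not isolated) | O=C=C/C(OCc1ccccc1)=C(/OC(C)=O)C(=C)CCCCCCCCCCCCCCC | intermediate
13 | 6-(benzyloxy)-4-oxo-2-pentadecylcyclohexa-1,5-dien-1-yl acetate (not isolated) | O=C1CC(CCCCCCCCCCCCCCC)=C(OC(C)=O)C(OCc2ccccc2)=C1 | intermediate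
14 | 2-(benzyloxy)-4-hydroxy-6-pentadecylphenyl acetate | CCCCCCCCCCCCCCCc1cc(O)cc(OCc2ccccc2)c1OC(C)=O | intermediate
15 | 2,4-dihydroxy-6-pentadecylphenyl acetate | CCCCCCCCCCCCCCCc1cc(O)cc(O)c1OC(C)=O | target

## Step count and risk

Total step count: 6. Longest linear sequence: 5 (steps 1, 2, 4, 5, 6); step 3 is the convergent branch.

**Step 5 (key step).**

- Risk: acetoxy is the weakest donor of the oxygen substituents used in this ring expansion. The 4π opening may therefore need more heat, and the outward preference may be smaller. Slower opening leaves time for a sigmatropic 1,3-transposition of the doubly allylic acetate and for intermolecular capture of the ketene.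
- Fallback: keep the ring construction but place the acetate afterwards by steric subtraction. It sets out from 10 and returns at 14.
- Alkoxide 10 is trapped with chlorotrimethylsilane to give 3-(benzyloxy)-4-(heptadec-1-en-2-yl)-4-[(trimethylsilyl)oxy]cyclobut-2-en-1-one F1, a strong-donor substrate of the best-established kind.
- Thermolysis of F1 in toluene should give 3-(benzyloxy)-5-pentadecyl-4-[(trimethylsilyl)oxy]phenol F2.
- Citric acid in methanol under argon frees 2-(benzyloxy)-6-pentadecylbenzene-1,4-diol F3.
- Acetic anhydride and pyridine give 2-(benzyloxy)-6-pentadecyl-1,4-phenylene diacetate F4.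
- One equivalent of pyrrolidine at 0 °C should cleave only the unhindered O4 acetate. The O1 acetate is shielded on both sides, so the product is 14.

**Step 4.**

- Risk: the unsubstituted ring carbon of 5 is a Michael position, and the vinylogous ester carbon can undergo addition–elimination, so attack at the wrong site may compete with 1,2-addition. Capture of the crowded tertiary alkoxide by the anhydride may be incomplete, and any residual organolithium would consume the anhydride.
- Fallback: separate C–C bond formation from acylation. It sets out from 10 and returns at 11.
- Alkoxide 10 is protonated with aqueous ammonium chloride to give 3-(benzyloxy)-4-(heptadec-1-en-2-yl)-4-hydroxycyclobut-2-en-1-one F5.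
- F5 is freed from products of wrong-site attack by chromatography.
- The neutral alcohol is then acetylated by nucleophilic catalysis (acetic anhydride, DMAP, triethylamine, 0 °C) to give 11.

**Step 2.**

- Risk: 5 is in effect the benzyl ester of a strong acid. Acid-promoted ionisation of the benzyl–oxygen bond, or hydrolysis of the vinylogous ester, may occur while the carbonyl is unmasked. Addition of a second hydride is the minor risk.
- Fallback: carry out the hydride chemistry on a robust secondary alkyl ester and bring in benzyl last under near-neutral conditions. It sets out from 1 and returns at 5.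
- Acid 1 is esterified azeotropically with propan-2-ol to diisopropyl squarate F6.
- The same hydride and acid sequence gives 3-isopropoxycyclobut-3-ene-1,2-dione F7.
- Aqueous acid hydrolysis gives semisquaric acid (3-hydroxycyclobut-3-ene-1,2-dione) F8.
- F8 is O-benzylated with benzyl 2,2,2-trichloroacetimidate in dichloromethane. The acidity of F8 activates the imidate without added catalyst, and the product is 5.

**Step 6.**

- Risk: once O2–H is free, the acetyl group can migrate from O1 to O2 through the five-membered orthoacid. This is most likely if the catalyst or its support carries acidic or basic residues, or if work-up is slow.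
- Fallback: select the acetate by subtraction instead of by placement, which also converges any scrambled material. It sets out from 14 and returns at 15.
- The crude hydrogenolysis product of 14 is peracetylated (acetic anhydride, pyridine) to 6-pentadecylbenzene-1,2,4-triyl triacetate F9.
- Lipase-catalysed butanolysis in methyl tert-butyl ether (immobilised Candida antarctica lipase B, butan-1-ol, 35 °C) should remove the two accessible acetates on O4 and O2. The doubly flanked O1 acetate is left in place, giving 15 under neutral conditions.

## Further compounds

F1 | step 5 | 3-(benzyloxy)-4-(heptadec-1-en-2-yl)-4-[(trimethylsilyl)oxy]cyclobut-2-en-1-one (racemic) | O=C1C=C(OCc2ccccc2)C1(O[Si](C)(C)C)C(=C)CCCCCCCCCCCCCCC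
F2 | step 5 | 3-(benzyloxy)-5-pentadecyl-4-[(trimethylsilyl)oxy]phenol | CCCCCCCCCCCCCCCc1cc(O)cc(OCc2ccccc2)c1O[Si](C)(C)C
F3 | step 5 | 2-(benzyloxy)-6-pentadecylbenzene-1,4-diol | CCCCCCCCCCCCCCCc1cc(O)cc(OCc2ccccc2)c1O
F4 | step 5 | 2-(benzyloxy)-6-pentadecyl-1,4-phenylene diacetate | CCCCCCCCCCCCCCCc1cc(OC(C)=O)cc(OCc2ccccc2)c1OC(C)=O
F5 | step 4 | 3-(benzyloxy)-4-(heptadec-1-en-2-yl)-4-hydroxycyclobut-2-en-1-one (racemic) | O=C1C=C(OCc2ccccc2)C1(O)C(=C)CCCCCCCCCCCCCCC
F6 | step 2 | diisopropyl squarate, 3,4-diisopropoxycyclobut-3-ene-1,2-dione | O=C1C(OC(C)C)=C(OC(C)C)C1=O
F7 | step 2 | 3-isopropoxycyclobut-3-ene-1,2-dione | O=C1C=C(OC(C)C)C1=O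
F8 | step 2 | semisquaric acid, 3-hydroxycyclobut-3-ene-1,2-dione | O=C1C=C(O)C1=O
F9 | step 6 | 6-pentadecylbenzene-1,2,4-triyl triacetate | CCCCCCCCCCCCCCCc1cc(OC(C)=O)cc(OC(C)=O)c1OC(C)=O
A1 | alternative 1 | 3,5-dimethoxybenzaldehyde | COc1cc(C=O)cc(OC)c1
A2 | alternative 1 | 5-pentadecylresorcinol | CCCCCCCCCCCCCCCc1cc(O)cc(O)c1
A3 | alternative 1 | 2,4-bis(benzyloxy)-6-pentadecylbenzaldehyde | CCCCCCCCCCCCCCCc1cc(OCc2ccccc2)cc(OCc2ccccc2)c1C=O
A4 | alternative 2 | tricosane-2,4,6,8-tetraone | CCCCCCCCCCCCCCCC(=O)CC(=O)CC(=O)CC(C)=O
A5 | alternative 2 | 1-(2,4-dihydroxy-6-pentadecylphenyl)ethan-1-one | CCCCCCCCCCCCCCCc1cc(O)cc(O)c1C(C)=O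
A6 | alternative 2 | 1-(2,4-dihydroxy-6-methylphenyl)hexadecan-1-one | CCCCCCCCCCCCCCCC(=O)c1c(C)cc(O)cc1O
A7 | alternative 3 | pentacarbonyl[(2E)-1,3-bis(benzyloxy)prop-2-en-1-ylidene]chromium | [C-]#[O+].[C-]#[O+].[C-]#[O+].[C-]#[O+].[C-]#[O+].[Cr]=C(OCc1ccccc1)/C=C/OCc1ccccc1
A8 | alternative 3 | heptadec-1-yne | C#CCCCCCCCCCCCCCCC
A9 | alternative 3 | 2,4-bis(benzyloxy)-6-pentadecylphenyl acetate | CCCCCCCCCCCCCCCc1cc(OCc2ccccc2)cc(OCc2ccccc2)c1OC(C)=O
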